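**Retrosynthetic overview**
- The target is a 5,7-dihydroxyisoflavone whose ring B carries 4'-OMe, 5'-OH and a 3'-(E)-3-methylbuta-1,3-dienyl group. The acid-sensitive diene is attached last, by Suzuki–Miyaura coupling of a 3'-bromo-isoflavone triol with an (E)-dienyl pinacol boronate.
- The strategy rests on the C3–C4 bond of ring C (the pyranone). C4 (the ring carbonyl carbon) derives from the formyl carbon on ring A and C3 (the aryl-bearing carbon) from the carbonyl carbon of a ring-B aryl ketone. Two carbonyl carbons can be joined only if C4 reacts as an acyl anion, which a carbene-catalysed crossed benzoin reaction provides.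
- The resulting 3-aryl-3-hydroxychroman-4-one is dehydrated across C2–C3 to the chromone, and the MOM ethers are then removed.
- The O1–C2 ether comes from O-alkylation of a bis-MOM salicylaldehyde (from 2,4,6-trihydroxybenzaldehyde) with a phenacyl bromide (from 3-bromo-4,5-dihydroxybenzaldehyde).
- Rings A and B are bought; ring C is the only ring formed.

Key step: step 8

Remark: the only stereo-element of the target is the (E) side-chain double bond; the carbinol centre created in the key step is made racemic on purpose, because the following dehydration destroys it.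

**Route**

Step 1
Reactants: 1 3-bromo-4,5-dihydroxybenzaldehyde
Product: 2 3-bromo-5-hydroxy-4-methoxybenzaldehyde
Conditions: MeI (1.1 equiv), Li2CO3 (1.2 equiv), DMF, 40 °C
Reagents that add atoms: iodomethane, CI
Why: Williamson ether synthesis under weak-base control, in which the 4-OH (para to the formyl group and ortho to bromine) is by far the more acidic phenol, so only its phenoxide forms and is methylated while the 5-OH stays free.

Step 2
Reactants: 2 3-bromo-5-hydroxy-4-methoxybenzaldehyde
Product: 3 3-bromo-4-methoxy-5-(methoxymethoxy)benzaldehyde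
Conditions: MOMCl, i-Pr2NEt, CH2Cl2, 0 °C to rt
Reagents that add atoms: chloromethyl methyl ether, COCCl
Why: MOM etherification of the remaining phenol masks it against the Grignard, bromination and alkylation steps and gives a group that acid removes at the end.

Step 3
Reactants: 3 3-bromo-4-methoxy-5-(methoxymethoxy)benzaldehyde
Product: 4 rac-1-[3-bromo-4-methoxy-5-(methoxymethoxy)phenyl]ethan-1-ol
Conditions: MeMgBr, THF, 0 °C; aq. NH4Cl
Reagents that add atoms: methylmagnesium bromide, C[Mg]Br
Why: Grignard addition to the aldehyde is fast at 0 °C whereas the aryl bromide does not exchange with MeMgBr, and the carbinol centre forms as a racemate that the next oxidation removes.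

Step 4
Reactants: 4 rac-1-[3-bromo-4-methoxy-5-(methoxymethoxy)phenyl]ethan-1-ol
Product: 5 1-[3-bromo-4-methoxy-5-(methoxymethoxy)phenyl]ethan-1-one
Conditions: Dess–Martin periodinane, CH2Cl2, rt
Reagents that add atoms: none
Why: Dess–Martin oxidation of the secondary benzylic alcohol runs under near-neutral conditions and should give the aryl methyl ketone without touching the MOM acetal or the aryl bromide.

Step 5
Reactants: 5 1-[3-bromo-4-methoxy-5-(methoxymethoxy)phenyl]ethan-1-one
Product: 7 2-bromo-1-[3-bromo-4-methoxy-5-(methoxymethoxy)phenyl]ethan-1-one, via silyl enol ether 6 (not isolated)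
Conditions: LiN(SiMe3)2, Me3SiCl, THF, −78 °C; then NBS, −78 to 0 °C
Reagents that add atoms: N-bromosuccinimide, O=C1CCC(=O)N1Br
Why: Enolate silylation followed by electrophilic bromination of the silyl enol ether with NBS is much faster than ring bromination and generates no HBr, so the α-bromo ketone should form with the MOM ether and the electron-rich ring intact.

Step 6
Reactants: 8 2,4,6-trihydroxybenzaldehyde
Product: 9 2-hydroxy-4,6-bis(methoxymethoxy)benzaldehyde
Conditions: MOMCl (2.1 equiv), i-Pr2NEt (2.5 equiv), CH2Cl2, 0 °C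
Reagents that add atoms: chloromethyl methyl ether, COCCl
Why: MOM etherification should stop at the bis-ether because the last ortho hydroxyl is held in a hydrogen bond to the formyl oxygen and is far less nucleophilic, a familiar selectivity of 2,4,6-trihydroxyaryl carbonyl compounds.

Step 7
Reactants: 7 2-bromo-1-[3-bromo-4-methoxy-5-(methoxymethoxy)phenyl]ethan-1-one, 9 2-hydroxy-4,6-bis(methoxymethoxy)benzaldehyde
Product: 10 2-{2-[3-bromo-4-methoxy-5-(methoxymethoxy)phenyl]-2-oxoethoxy}-4,6-bis(methoxymethoxy)benzaldehyde
Conditions: K2CO3, DMF, 0 °C to rt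
Reagents that add atoms: none
Why: Williamson ether synthesis in which the phenoxide of 9 displaces the activated phenacyl bromide by SN2, the weak base and room temperature keeping the product from going on to the intramolecular aldol (Rap–Stoermer) condensation.

Step 8
Reactants: 10 2-{2-[3-bromo-4-methoxy-5-(methoxymethoxy)phenyl]-2-oxoethoxy}-4,6-bis(methoxymethoxy)benzaldehyde
Product: 11 rac-3-[3-bromo-4-methoxy-5-(methoxymethoxy)phenyl]-3-hydroxy-5,7-bis(methoxymethoxy)-2,3-dihydro-4H-chromen-4-one
Conditions: 2-phenyl-6,7-dihydro-5H-pyrrolo[2,1-c][1,2,4]triazol-2-ium tetrafluoroborate (20 mol%), 1,8-diazabicyclo[5.4.0]undec-7-ene (DBU, 18 mol%), THF, 25 to 40 °C, argon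
Reagents that add atoms: none
Why: DBU frees the triazolylidene, which adds to the formyl carbon of 10; proton transfer gives the Breslow enaminol, whose former aldehyde carbon (the future C4) attacks the tethered aryl ketone carbonyl (the future C3) as an acyl anion equivalent, and collapse of the adduct releases the carbene and the α-ketol 11. The closest known reaction type is the carbene-catalysed intramolecular crossed aldehyde–ketone benzoin reaction of 2-(2-aryl-2-oxoethoxy)benzaldehydes to 3-aryl-3-hydroxychroman-4-ones. Ring C is closed by the new C3–C4 bond in a 6-exo-trig mode. The C3 carbinol centre is formed without control, as a racemate, because catalyst and substrate are achiral, which is acceptable since C3 becomes trigonal in step 9. The step needs chemoselectivity for aldehyde-as-donor and ketone-as-acceptor: only the single formyl group can form a Breslow intermediate, homo-benzoin between two di-ortho-alkoxy aldehydes is sterically blocked, and the two-atom O–CH2 tether holds the ketone carbonyl in reach for six-membered closure. Keeping DBU below the azolium loading leaves little free base, so that the competing base-mediated aldol condensation of the O–CH2 group onto the aldehyde stays slow.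

Step 9
Reactants: 11 rac-3-[3-bromo-4-methoxy-5-(methoxymethoxy)phenyl]-3-hydroxy-5,7-bis(methoxymethoxy)-2,3-dihydro-4H-chromen-4-one
Product: 13 3-[3-bromo-4-methoxy-5-(methoxymethoxy)phenyl]-5,7-bis(methoxymethoxy)-4H-chromen-4-one, via chlorosulfite ester 12 (not isolated)
Conditions: SOCl2, pyridine, CH2Cl2, 0 °C to rt
Reagents that add atoms: none
Why: Dehydration of the tertiary α-ketol through its chlorosulfite (E2-type elimination with pyridine) can give only the C2=C3 bond because the only β-hydrogens sit on C2, is driven by formation of the conjugated 4-pyranone, removes the racemic C3 centre, and is buffered so that the MOM ethers stay in place.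

Step 10
Reactants: 13 3-[3-bromo-4-methoxy-5-(methoxymethoxy)phenyl]-5,7-bis(methoxymethoxy)-4H-chromen-4-one
Product: 14 3-(3-bromo-5-hydroxy-4-methoxyphenyl)-5,7-dihydroxy-4H-chromen-4-one
Conditions: HCl (1.25 M in MeOH), THF, 45 °C
Reagents that add atoms: none
Why: Acid-catalysed transacetalisation in methanol should cleave the three aryl MOM ethers to the free phenols while the chromone, the aryl bromide and the methyl ether are inert, and it is placed before the acid-sensitive diene is introduced.

Step 11
Reactants: 15 2-methylbut-1-en-3-yne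
Product: 16 4,4,5,5-tetramethyl-2-[(1E)-3-methylbuta-1,3-dien-1-yl]-1,3,2-dioxaborolane
Conditions: HBpin, Cp2ZrHCl (5 mol%), Et3N (10 mol%), sealed tube, 50 °C
Reagents that add atoms: pinacolborane (4,4,5,5-tetramethyl-1,3,2-dioxaborolane), CC1(C)OBOC1(C)C
Why: Zirconocene-catalysed alkyne hydroboration proceeds by syn-hydrozirconation of the terminal alkyne (much faster than that of the 1,1-disubstituted alkene) and zirconium-to-boron exchange with retention, which places boron on the terminal carbon and sets the (E) geometry of the target.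

Step 12
Reactants: 14 3-(3-bromo-5-hydroxy-4-methoxyphenyl)-5,7-dihydroxy-4H-chromen-4-one, 16 4,4,5,5-tetramethyl-2-[(1E)-3-methylbuta-1,3-dien-1-yl]-1,3,2-dioxaborolane
Product: 17 5,7-dihydroxy-3-{3-hydroxy-4-methoxy-5-[(1E)-3-methylbuta-1,3-dien-1-yl]phenyl}-4H-chromen-4-one
Conditions: Pd(OAc)2 (5 mol%), SPhos (2-dicyclohexylphosphino-2',6'-dimethoxybiphenyl, 10 mol%), K3PO4, 1,4-dioxane/H2O, 80 °C, degassed
Reagents that add atoms: none
Why: Suzuki–Miyaura coupling in which zerovalent palladium formed in situ inserts into the Ar–Br bond, the alkenylboronate transmetalates with retention of the (E) geometry and reductive elimination forms the aryl–dienyl bond, the free phenols being tolerated as phenoxides and the bulky biaryl phosphine coping with the ortho-methoxy, electron-rich bromide.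

**Compound list**

1 | 3-bromo-4,5-dihydroxybenzaldehyde | O=Cc1cc(O)c(O)c(Br)c1 | starting material
2 | 3-bromo-5-hydroxy-4-methoxybenzaldehyde | O=Cc1cc(O)c(OC)c(Br)c1 | intermediate
3 | 3-bromo-4-methoxy-5-(methoxymethoxy)benzaldehyde | O=Cc1cc(OCOC)c(OC)c(Br)c1 | intermediate
4 | rac-1-[3-bromo-4-methoxy-5-(methoxymethoxy)phenyl]ethan-1-ol | CC(O)c1cc(OCOC)c(OC)c(Br)c1 | intermediate
5 | 1-[3-bromo-4-methoxy-5-(methoxymethoxy)phenyl]ethan-1-one | CC(=O)c1cc(OCOC)c(OC)c(Br)c1 | intermediate
6 | ({1-[3-bromo-4-methoxy-5-(methoxymethoxy)phenyl]ethenyl}oxy)(trimethyl)silane (silyl enol ether, not isolated) | C=C(O[Si](C)(C)C)c1cc(OCOC)c(OC)c(Br)c1 | intermediate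
7 | 2-bromo-1-[3-bromo-4-methoxy-5-(methoxymethoxy)phenyl]ethan-1-one | O=C(CBr)c1cc(OCOC)c(OC)c(Br)c1 | intermediate
8 | 2,4,6-trihydroxybenzaldehyde | O=Cc1c(O)cc(O)cc1O | starting material
9 | 2-hydroxy-4,6-bis(methoxymethoxy)benzaldehyde | O=Cc1c(O)cc(OCOC)cc1OCOC | intermediate
10 | 2-{2-[3-bromo-4-methoxy-5-(methoxymethoxy)phenyl]-2-oxoethoxy}-4,6-bis(methoxymethoxy)benzaldehyde | O=Cc1c(OCC(=O)c2cc(Br)c(OC)c(OCOC)c2)cc(OCOC)cc1OCOC | intermediate
11 | rac-3-[3-bromo-4-methoxy-5-(methoxymethoxy)phenyl]-3-hydroxy-5,7-bis(methoxymethoxy)-2,3-dihydro-4H-chromen-4-one | COCOc1cc(OCOC)c2c(c1)OCC(O)(c1cc(Br)c(OC)c(OCOC)c1)C2=O | intermediate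
12 | 3-[3-bromo-4-methoxy-5-(methoxymethoxy)phenyl]-5,7-bis(methoxymethoxy)-4-oxo-3,4-dihydro-2H-chromen-3-yl chlorosulfite (chlorosulfite ester, not isolated) | COCOc1cc(OCOC)c2c(c1)OCC(OS(=O)Cl)(c1cc(Br)c(OC)c(OCOC)c1)C2=O | intermediate
13 | 3-[3-bromo-4-methoxy-5-(methoxymethoxy)phenyl]-5,7-bis(methoxymethoxy)-4H-chromen-4-one | COCOc1cc(OCOC)c2c(c1)occ(-c1cc(Br)c(OC)c(OCOC)c1)c2=O | intermediate
14 | 3-(3-bromo-5-hydroxy-4-methoxyphenyl)-5,7-dihydroxy-4H-chromen-4-one | COc1c(O)cc(-c2coc3cc(O)cc(O)c3c2=O)cc1Br | intermediate
15 | 2-methylbut-1-en-3-yne | C=C(C)C#C | starting material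
16 | 4,4,5,5-tetramethyl-2-[(1E)-3-methylbuta-1,3-dien-1-yl]-1,3,2-dioxaborolane | C=C(C)/C=C/B1OC(C)(C)C(C)(C)O1 | intermediate
17 | 5,7-dihydroxy-3-{3-hydroxy-4-methoxy-5-[(1E)-3-methylbuta-1,3-dien-1-yl]phenyl}-4H-chromen-4-one | C=C(C)/C=C/c1cc(-c2coc3cc(O)cc(O)c3c2=O)cc(O)c1OC | target

**Step count**
Total: 12 steps. Longest linear sequence: 10 steps (steps 1–5, 7–10 and 12).

**Steps most likely to fail, with fallbacks**

Step 8. The Breslow intermediate may form slowly at the hindered, electron-rich di-ortho-alkoxy aldehyde. Base-mediated intramolecular aldol condensation and air oxidation of the acyl anion equivalent could then overtake the ring closure. The fallback abandons the C3–C4 closure and builds ring C from a deoxybenzoin; it sets out from ketone 5 and returns at 14.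
- Willgerodt–Kindler reaction of 5 (S8, morpholine, 130 °C) should give the thioamide 2-[3-bromo-4-methoxy-5-(methoxymethoxy)phenyl]-1-(morpholin-4-yl)ethane-1-thione F1.
- Hydrolysis (KOH, aq. EtOH, reflux, then careful acidification) should give [3-bromo-4-methoxy-5-(methoxymethoxy)phenyl]acetic acid F2.
- Friedel–Crafts acylation of phloroglucinol (benzene-1,3,5-triol) with F2 in BF3·OEt2 at 85 °C, with loss of the MOM group, should give the deoxybenzoin 2-(3-bromo-5-hydroxy-4-methoxyphenyl)-1-(2,4,6-trihydroxyphenyl)ethan-1-one F3.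
- Formylative cyclisation (DMF, MsCl, BF3·OEt2, 70 °C) inserts C2 and should close ring C to give 14, from which step 12 follows.

Step 9. The tertiary chlorosulfite may undergo substitution without elimination, or the α-ketol may rearrange with ring contraction before the C2=C3 bond forms. The fallback replaces dehydration by reduction and re-oxidation; it sets out from 11 and returns at 13.
- Reductive removal of the tertiary hydroxyl with SmI2 (THF/MeOH, −78 °C, the known deoxygenation of α-hydroxy ketones) should give the isoflavanone rac-3-[3-bromo-4-methoxy-5-(methoxymethoxy)phenyl]-5,7-bis(methoxymethoxy)-2,3-dihydro-4H-chromen-4-one F4.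
- Dehydrogenation with DDQ (1,4-dioxane, 90 °C) should introduce the C2=C3 bond and give 13.

Step 12. Protodeboronation or oligomerisation of the dienylboronate, together with slow oxidative addition into the electron-rich, ortho-substituted bromide of the multiply deprotonated substrate, could starve the coupling. The fallback builds the diene in two stages without a boronate; it sets out from 14 and returns at 17.
- Heck reaction of 14 with 2-methylbut-3-en-2-ol (Pd(OAc)2, P(o-tol)3, Et3N, DMF, 100 °C) should give the (E)-allylic tertiary alcohol 5,7-dihydroxy-3-{3-hydroxy-5-[(1E)-3-hydroxy-3-methylbut-1-en-1-yl]-4-methoxyphenyl}-4H-chromen-4-one F5.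
- Mild acid-catalysed dehydration of this tertiary allylic alcohol (pyridinium p-toluenesulfonate, toluene/1,4-dioxane, 80 °C, 4 Å molecular sieves) should give target 17.

**Further compounds**
F1 | step 8 | 2-[3-bromo-4-methoxy-5-(methoxymethoxy)phenyl]-1-(morpholin-4-yl)ethane-1-thione | S=C(Cc1cc(OCOC)c(OC)c(Br)c1)N1CCOCC1
F2 | step 8 | [3-bromo-4-methoxy-5-(methoxymethoxy)phenyl]acetic acid | OC(=O)Cc1cc(OCOC)c(OC)c(Br)c1
F3 | step 8 | 2-(3-bromo-5-hydroxy-4-methoxyphenyl)-1-(2,4,6-trihydroxyphenyl)ethan-1-one | O=C(Cc1cc(O)c(OC)c(Br)c1)c1c(O)cc(O)cc1O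
F4 | step 9 | rac-3-[3-bromo-4-methoxy-5-(methoxymethoxy)phenyl]-5,7-bis(methoxymethoxy)-2,3-dihydro-4H-chromen-4-one | COCOc1cc(OCOC)c2c(c1)OCC(c1cc(Br)c(OC)c(OCOC)c1)C2=O
F5 | step 12 | 5,7-dihydroxy-3-{3-hydroxy-5-[(1E)-3-hydroxy-3-methylbut-1-en-1-yl]-4-methoxyphenyl}-4H-chromen-4-one | CC(C)(O)/C=C/c1cc(-c2coc3cc(O)cc(O)c3c2=O)cc(O)c1OC
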